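The route rests on cutting the C7–C8 bond of ring B (C5–C6–C7–C8–C9–C10) as a C7=C8 olefin whose C7 carries the future carbinol carbon C11 as an ester. Ring A is built first, with both side-chain stereocentres, by two organocatalytic steps. A three-component methylcuprate addition/enolate alkylation then sets quaternary C10 and C5, leaving an allyl arm on C10 and a 2-(methoxycarbonyl)allyl arm on C5, trans to each other. Ring-closing metathesis of this diene closes ring B last. It exploits that C7 and C8 are the two ring B carbons lying between these arms, so the closure gives a trans-fused cyclohexene ester. Hydrogenation, threefold methyl addition, diformylation and demethylation finish the target.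

Key step: step 6

Remark on numbering: ring A = C1–C2–C3–C4–C5–C10, ring B = C5–C6–C7–C8–C9–C10. C1 carries the benzylic carbon C1′, C4 the tertiary OH, C7 the carbinol carbon C11, C10 the angular methyl.
Remark on stereochemistry: the target is trans-fused with C1′ R, C1 S, C4 R, C5 S, C7 S, C10 R. Where a name and a SMILES string differ, the SMILES string is meant.
Assumption: compounds 1, 2, 4 and 9 and all catalysts are commercial.

Step 1
Reactants: 1 1,3,5-trimethoxybenzene; 2 (2E)-5-methylhex-2-enal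
Product: 3 (3R)-5-methyl-3-(2,4,6-trimethoxyphenyl)hexanal
Conditions: (2S,5S)-5-benzyl-2-tert-butyl-3-methylimidazolidin-4-one·TFA (20 mol%), CHCl3, −20 °C
Reagents that add atoms: none
Why: Iminium-catalysed enantioselective Friedel–Crafts conjugate alkylation, in which the benzyl group of the catalyst shields one face of the E-iminium ion so that the arene should add to the other and set C1′ as R.

Step 2
Reactants: 3 (3R)-5-methyl-3-(2,4,6-trimethoxyphenyl)hexanal; 4 but-3-en-2-one
Product: 6 (4R)-4-[(1R)-3-methyl-1-(2,4,6-trimethoxyphenyl)butyl]cyclohex-2-en-1-one, via keto-aldehyde 5 (not isolated)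
Conditions: (S)-2-[methoxy(diphenyl)methyl]pyrrolidine (10 mol%), ethyl 3,4-dihydroxybenzoate (20 mol%), neat, 4 °C; then LiOH·H2O, i-PrOH, rt
Reagents that add atoms: none
Why: Enamine-catalysed Michael addition followed by intramolecular aldol condensation (organocatalytic Robinson annulation), in which the diphenylmethyl ether group blocks one face of the E-enamine so that C1 should be set by the catalyst and then become the non-epimerisable γ-carbon of the enone; the existing C1′ centre may reinforce or oppose this.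

Step 3
Reactants: 6 (4R)-4-[(1R)-3-methyl-1-(2,4,6-trimethoxyphenyl)butyl]cyclohex-2-en-1-one
Product: 7 trimethyl({(3S,4R)-4-[(1R)-3-methyl-1-(2,4,6-trimethoxyphenyl)butyl]-3-(prop-2-en-1-yl)cyclohex-1-en-1-yl}oxy)silane
Conditions: allylMgBr, CuBr·SMe2 (1 equiv), TMSCl, THF, −78 °C; Et3N, aq. NaHCO3
Reagents that add atoms: allylmagnesium bromide, C=CC[Mg]Br; chlorotrimethylsilane, C[Si](C)(C)Cl
Why: Silyl-accelerated conjugate addition of allylcopper, which suppresses 1,2-addition and traps the enolate as the regio-defined silyl enol ether; the allyl group should enter trans to the C1 side chain, but this C10 centre is erased in step 4.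

Step 4
Reactants: 7 trimethyl({(3S,4R)-4-[(1R)-3-methyl-1-(2,4,6-trimethoxyphenyl)butyl]-3-(prop-2-en-1-yl)cyclohex-1-en-1-yl}oxy)silane
Product: 8 (4S)-4-[(1R)-3-methyl-1-(2,4,6-trimethoxyphenyl)butyl]-3-(prop-2-en-1-yl)cyclohex-2-en-1-one
Conditions: IBX, 4-methoxypyridine N-oxide, DMSO, rt
Reagents that add atoms: none
Why: IBX dehydrogenation of a silyl enol ether (a metal-free Saegusa-type oxidation) should regenerate the enone regiospecifically as C5=C10, since the only β-hydrogen sits on C10, without touching the terminal olefin or C1.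

Step 5
Reactants: 8 (4S)-4-[(1R)-3-methyl-1-(2,4,6-trimethoxyphenyl)butyl]-3-(prop-2-en-1-yl)cyclohex-2-en-1-one; 9 methyl 2-(bromomethyl)prop-2-enoate
Product: 11 methyl 2-({(1S,2R,3S)-2-methyl-3-[(1R)-3-methyl-1-(2,4,6-trimethoxyphenyl)butyl]-6-oxo-2-(prop-2-en-1-yl)cyclohexyl}methyl)prop-2-enoate, via lithium enolate 10 (not isolated)
Conditions: Me2CuLi (from MeLi and CuI), Et2O, −20 → 0 °C; then 9 (excess), HMPA, THF, −78 → 0 °C
Reagents that add atoms: lithium dimethylcuprate, [Li+].C[Cu-]C
Why: Tandem cuprate conjugate addition/enolate alkylation (three components), in which methyl should add anti to the pseudoaxial C1 side chain to set C10 (methyl trans to the side chain), and the regio-defined enolate should then be C-alkylated by the allylic bromide on the face anti to both the side chain and the allyl arm, setting C5 with the C6 arm trans to the C9 arm.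

Step 6
Reactants: 11 methyl 2-({(1S,2R,3S)-2-methyl-3-[(1R)-3-methyl-1-(2,4,6-trimethoxyphenyl)butyl]-6-oxo-2-(prop-2-en-1-yl)cyclohexyl}methyl)prop-2-enoate
Product: 12 methyl (4aR,5S,8aS)-4a-methyl-5-[(1R)-3-methyl-1-(2,4,6-trimethoxyphenyl)butyl]-8-oxo-1,4,4a,5,6,7,8,8a-octahydronaphthalene-2-carboxylate
Conditions: second-generation Grubbs catalyst (5 mol%), CH2Cl2 (0.005 M), 40 °C
Reagents that add atoms: none
Why: The ruthenium alkylidene should initiate at the monosubstituted allyl olefin on C10, engage the 1,1-disubstituted acrylate olefin of the C5 arm through a ruthenacyclobutane and expel ethene, forming the C7=C8 bond. The closest known reaction type is ring-closing metathesis of an allyl group onto a 2-substituted acrylate to give a cyclic trisubstituted enoate. Ring B closes as a six-membered ring with both olefin carbons inside the new ring. No stereocentre is created: the trans ring fusion is carried in from step 5 as the trans relation of the two arms, which sit diequatorial on the ring A chair and are therefore within reach of each other. The selectivity needed is ring closure over cross-metathesis, which high dilution, the quaternary C10 (Thorpe–Ingold effect) and the poor homodimerisation of the acrylate olefin should secure. Ketone, ester and trimethoxyarene are inert to the catalyst.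

Step 7
Reactants: 12 methyl (4aR,5S,8aS)-4a-methyl-5-[(1R)-3-methyl-1-(2,4,6-trimethoxyphenyl)butyl]-8-oxo-1,4,4a,5,6,7,8,8a-octahydronaphthalene-2-carboxylate
Product: 13 methyl (2S,4aR,5S,8aS)-4a-methyl-5-[(1R)-3-methyl-1-(2,4,6-trimethoxyphenyl)butyl]-8-oxodecahydronaphthalene-2-carboxylate
Conditions: H2 (1 atm), 10% Pd/C, EtOAc, rt
Reagents that add atoms: none
Why: Heterogeneous hydrogenation should deliver hydrogen to the enoate from the face opposite the axial angular methyl (which is syn-axial to C8), placing H7 anti to that methyl and the ester equatorial; the neutral conditions leave C5, the ketone, the ester and the arene unchanged.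

Step 8
Reactants: 13 methyl (2S,4aR,5S,8aS)-4a-methyl-5-[(1R)-3-methyl-1-(2,4,6-trimethoxyphenyl)butyl]-8-oxodecahydronaphthalene-2-carboxylate
Product: 14 (1R,4S,4aR,7S,8aS)-7-(2-hydroxypropan-2-yl)-1,4a-dimethyl-4-[(1R)-3-methyl-1-(2,4,6-trimethoxyphenyl)butyl]decahydronaphthalen-1-ol
Conditions: MeLi (excess), CeCl3, THF, −78 → 0 °C; aq. NH4Cl
Reagents that add atoms: methyllithium, C[Li]
Why: Organocerium 1,2-addition, whose low basicity suppresses enolisation and so protects C5; the ester takes two methyl groups, and the C4 ketone should be attacked along the equatorial line because axial approach is blocked by the 1,3-syn-axial C10 methyl, giving the axial C4–OH cis to that methyl.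

Step 9
Reactants: 14 (1R,4S,4aR,7S,8aS)-7-(2-hydroxypropan-2-yl)-1,4a-dimethyl-4-[(1R)-3-methyl-1-(2,4,6-trimethoxyphenyl)butyl]decahydronaphthalen-1-ol
Product: 16 5-[(1R)-1-[(1S,4R,4aS,6S,8aR)-4-hydroxy-6-(2-hydroxypropan-2-yl)-4,8a-dimethyldecahydronaphthalen-1-yl]-3-methylbutyl]-2,4,6-trimethoxybenzene-1,3-dicarbaldehyde, via lithium hemiaminal 15 (not isolated)
Conditions: n-BuLi (3.3 equiv), TMEDA, THF, 0 °C → rt; DMF (1.1 equiv), −78 → 0 °C; n-BuLi (1.5 equiv), 0 °C → rt; DMF (3 equiv); aq. NH4Cl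
Reagents that add atoms: N,N-dimethylformamide, CN(C)C=O
Why: Directed ortho-metalation/formylation, in which each free ring position is flanked by two methoxy groups and should be lithiated selectively after the two hydroxyls are deprotonated; the first DMF adduct stays masked as its α-amino alkoxide while the second position is metalated and formylated.

Step 10
Reactants: 16 5-[(1R)-1-[(1S,4R,4aS,6S,8aR)-4-hydroxy-6-(2-hydroxypropan-2-yl)-4,8a-dimethyldecahydronaphthalen-1-yl]-3-methylbutyl]-2,4,6-trimethoxybenzene-1,3-dicarbaldehyde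
Product: 17 5-[(1R)-1-[(1S,4R,4aS,6S,8aR)-4-hydroxy-6-(2-hydroxypropan-2-yl)-4,8a-dimethyldecahydronaphthalen-1-yl]-3-methylbutyl]-2,4,6-trihydroxybenzene-1,3-dicarbaldehyde
Conditions: NaSEt (excess), DMF, 120 °C; then cold dilute HCl to pH 3
Reagents that add atoms: none
Why: Thiolate SN2 O-demethylation, made possible because every methoxy group is ortho or para to a formyl group and so leaves as a stabilised phenoxide; the basic medium should spare both tertiary alcohols and no stereocentre is touched.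

Compound list
1 | 1,3,5-trimethoxybenzene | COc1cc(OC)cc(OC)c1 | starting material
2 | (2E)-5-methylhex-2-enal | CC(C)C/C=C/C=O | starting material
3 | (3R)-5-methyl-3-(2,4,6-trimethoxyphenyl)hexanal | CC(C)C[C@@H](c1c(OC)cc(OC)cc1OC)CC=O | intermediate
4 | but-3-en-2-one (methyl vinyl ketone) | CC(=O)C=C | starting material
5 | (2S,3R)-5-methyl-2-(3-oxobutyl)-3-(2,4,6-trimethoxyphenyl)hexanal | CC(C)C[C@@H](c1c(OC)cc(OC)cc1OC)[C@@H](C=O)CCC(C)=O | intermediate
6 | (4R)-4-[(1R)-3-methyl-1-(2,4,6-trimethoxyphenyl)butyl]cyclohex-2-en-1-one | CC(C)C[C@@H](c1c(OC)cc(OC)cc1OC)[C@@H]1CCC(=O)C=C1 | intermediate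
7 | trimethyl({(3S,4R)-4-[(1R)-3-methyl-1-(2,4,6-trimethoxyphenyl)butyl]-3-(prop-2-en-1-yl)cyclohex-1-en-1-yl}oxy)silane | CC(C)C[C@@H](c1c(OC)cc(OC)cc1OC)[C@@H]1CCC(O[Si](C)(C)C)=C[C@H]1CC=C | intermediate
8 | (4S)-4-[(1R)-3-methyl-1-(2,4,6-trimethoxyphenyl)butyl]-3-(prop-2-en-1-yl)cyclohex-2-en-1-one | CC(C)C[C@@H](c1c(OC)cc(OC)cc1OC)[C@@H]1CCC(=O)C=C1CC=C | intermediate
9 | methyl 2-(bromomethyl)prop-2-enoate | COC(=O)C(=C)CBr | starting material
10 | lithium (3R,4S)-3-methyl-4-[(1R)-3-methyl-1-(2,4,6-trimethoxyphenyl)butyl]-3-(prop-2-en-1-yl)cyclohex-1-en-1-olate | CC(C)C[C@@H](c1c(OC)cc(OC)cc1OC)[C@@H]1CCC(O[Li])=C[C@]1(C)CC=C | intermediate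
11 | methyl 2-({(1S,2R,3S)-2-methyl-3-[(1R)-3-methyl-1-(2,4,6-trimethoxyphenyl)butyl]-6-oxo-2-(prop-2-en-1-yl)cyclohexyl}methyl)prop-2-enoate | CC(C)C[C@@H](c1c(OC)cc(OC)cc1OC)[C@@H]1CCC(=O)[C@@H](CC(=C)C(=O)OC)[C@]1(C)CC=C | intermediate
12 | methyl (4aR,5S,8aS)-4a-methyl-5-[(1R)-3-methyl-1-(2,4,6-trimethoxyphenyl)butyl]-8-oxo-1,4,4a,5,6,7,8,8a-octahydronaphthalene-2-carboxylate | CC(C)C[C@@H](c1c(OC)cc(OC)cc1OC)[C@@H]1CCC(=O)[C@H]2CC(C(=O)OC)=CC[C@]12C | intermediate
13 | methyl (2S,4aR,5S,8aS)-4a-methyl-5-[(1R)-3-methyl-1-(2,4,6-trimethoxyphenyl)butyl]-8-oxodecahydronaphthalene-2-carboxylate | CC(C)C[C@@H](c1c(OC)cc(OC)cc1OC)[C@@H]1CCC(=O)[C@H]2C[C@@H](C(=O)OC)CC[C@]12C | intermediate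
14 | (1R,4S,4aR,7S,8aS)-7-(2-hydroxypropan-2-yl)-1,4a-dimethyl-4-[(1R)-3-methyl-1-(2,4,6-trimethoxyphenyl)butyl]decahydronaphthalen-1-ol | CC(C)C[C@@H](c1c(OC)cc(OC)cc1OC)[C@@H]1CC[C@@](C)(O)[C@H]2C[C@@H](C(C)(C)O)CC[C@]12C | intermediate
15 | mono-formyl adduct of 14 held as its lithium α-(dimethylamino)benzyloxide, both tertiary hydroxyls as lithium alkoxides | CC(C)C[C@@H](c1c(OC)cc(OC)c(C(O[Li])N(C)C)c1OC)[C@@H]1CC[C@@](C)(O[Li])[C@H]2C[C@@H](C(C)(C)O[Li])CC[C@]12C | intermediate
16 | 5-[(1R)-1-[(1S,4R,4aS,6S,8aR)-4-hydroxy-6-(2-hydroxypropan-2-yl)-4,8a-dimethyldecahydronaphthalen-1-yl]-3-methylbutyl]-2,4,6-trimethoxybenzene-1,3-dicarbaldehyde | CC(C)C[C@@H](c1c(OC)c(C=O)c(OC)c(C=O)c1OC)[C@@H]1CC[C@@](C)(O)[C@H]2C[C@@H](C(C)(C)O)CC[C@]12C | intermediate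
17 | 5-[(1R)-1-[(1S,4R,4aS,6S,8aR)-4-hydroxy-6-(2-hydroxypropan-2-yl)-4,8a-dimethyldecahydronaphthalen-1-yl]-3-methylbutyl]-2,4,6-trihydroxybenzene-1,3-dicarbaldehyde (CNP0409870.5) | CC(C)C[C@@H](c1c(O)c(C=O)c(O)c(C=O)c1O)[C@@H]1CC[C@@](C)(O)[C@H]2C[C@@H](C(C)(C)O)CC[C@]12C | target

Total step count: 10
Longest linear sequence: 10 steps (from 1 and 2 to 17)

Steps most likely to fail

Step 1. The trimethoxyarene may be too weak a π-nucleophile for the iminium ion, so that conversion stalls and an uncatalysed background alkylation lowers the enantiomeric purity. The fallback sets out from 2 and 1 and comes back at 3. Enal 2 is oxidised (NaClO2, NaH2PO4, 2-methylbut-2-ene) to (2E)-5-methylhex-2-enoic acid F1, which oxalyl chloride converts into (2E)-5-methylhex-2-enoyl chloride F2. Acylation of lithiated (4S)-4-phenyl-1,3-oxazolidin-2-one with F2 gives (4S)-3-[(2E)-5-methylhex-2-enoyl]-4-phenyl-1,3-oxazolidin-2-one F3. Arene 1 is lithiated (n-BuLi, THF, 0 °C) to (2,4,6-trimethoxyphenyl)lithium F4 and transmetalated with MgBr2·OEt2 to (2,4,6-trimethoxyphenyl)magnesium bromide F5. Its CuBr·SMe2-mediated conjugate addition to the chelated imide F3, anti to the 4-phenyl group, should give (4S)-3-[(3R)-5-methyl-3-(2,4,6-trimethoxyphenyl)hexanoyl]-4-phenyl-1,3-oxazolidin-2-one F6. LiBH4 reduction releases the auxiliary and gives (3R)-5-methyl-3-(2,4,6-trimethoxyphenyl)hexan-1-ol F7, and Dess–Martin oxidation returns aldehyde 3.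

Step 5. C-alkylation of the hindered enolate next to the new quaternary centre may be slow, so that anionic oligomerisation of the acrylate electrophile takes over. The fallback sets out from 8 and comes back at 11. Enolate 10 is generated as before but trapped with propargyl bromide, a compact electrophile that cannot act as a Michael acceptor, to give (2S,3R,4S)-3-methyl-4-[(1R)-3-methyl-1-(2,4,6-trimethoxyphenyl)butyl]-3-(prop-2-en-1-yl)-2-(prop-2-yn-1-yl)cyclohexan-1-one F8. Markovnikov methoxycarbonylation of the terminal alkyne (Pd(OAc)2, 2-(diphenylphosphino)pyridine, MsOH, CO, MeOH) then builds the 2-substituted acrylate and returns 11; the alkyne should react in preference to the allyl olefin.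

Step 9. The second deprotonation, on a ring that already carries the anionic hemiaminal, may be incomplete, leaving mono-aldehyde. The fallback sets out from 14 and comes back at 16. Both free ring positions of 14 are brominated with NBS (MeCN, 0 °C) to give (1R,4S,4aR,7S,8aS)-4-[(1R)-1-(3,5-dibromo-2,4,6-trimethoxyphenyl)-3-methylbutyl]-7-(2-hydroxypropan-2-yl)-1,4a-dimethyldecahydronaphthalen-1-ol F9. After deprotonation of the two hydroxyls, bromine–lithium exchange (n-BuLi, THF, −78 °C) and DMF quench, run twice in sequence, should give 16.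

Further compounds
F1 | step 1 | (2E)-5-methylhex-2-enoic acid | CC(C)C/C=C/C(=O)O
F2 | step 1 | (2E)-5-methylhex-2-enoyl chloride | CC(C)C/C=C/C(=O)Cl
F3 | step 1 | (4S)-3-[(2E)-5-methylhex-2-enoyl]-4-phenyl-1,3-oxazolidin-2-one | CC(C)C/C=C/C(=O)N1C(=O)OC[C@@H]1c1ccccc1
F4 | step 1 | (2,4,6-trimethoxyphenyl)lithium | [Li]c1c(OC)cc(OC)cc1OC
F5 | step 1 | (2,4,6-trimethoxyphenyl)magnesium bromide | Br[Mg]c1c(OC)cc(OC)cc1OC
F6 | step 1 | (4S)-3-[(3R)-5-methyl-3-(2,4,6-trimethoxyphenyl)hexanoyl]-4-phenyl-1,3-oxazolidin-2-one | CC(C)C[C@@H](c1c(OC)cc(OC)cc1OC)CC(=O)N1C(=O)OC[C@@H]1c1ccccc1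
F7 | step 1 | (3R)-5-methyl-3-(2,4,6-trimethoxyphenyl)hexan-1-ol | CC(C)C[C@@H](c1c(OC)cc(OC)cc1OC)CCO
F8 | step 5 | (2S,3R,4S)-3-methyl-4-[(1R)-3-methyl-1-(2,4,6-trimethoxyphenyl)butyl]-3-(prop-2-en-1-yl)-2-(prop-2-yn-1-yl)cyclohexan-1-one | CC(C)C[C@@H](c1c(OC)cc(OC)cc1OC)[C@@H]1CCC(=O)[C@@H](CC#C)[C@]1(C)CC=C
F9 | step 9 | (1R,4S,4aR,7S,8aS)-4-[(1R)-1-(3,5-dibromo-2,4,6-trimethoxyphenyl)-3-methylbutyl]-7-(2-hydroxypropan-2-yl)-1,4a-dimethyldecahydronaphthalen-1-ol | CC(C)C[C@@H](c1c(OC)c(Br)c(OC)c(Br)c1OC)[C@@H]1CC[C@@](C)(O)[C@H]2C[C@@H](C(C)(C)O)CC[C@]12C
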